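**Plan**

1. Retrosynthesis, last bonds first: the oxirane C4–O–C5 is cut back to the 4Z alkene beside a free C6 alcohol, the lactone bond C12–O8 to a C12 alcohol and a C8 alcohol, and the O9 isobutyrate with the C9–H bond to a C9 ketone.
2. The ten-membered ring is then traced back to a tricyclic ketone by re-forming the σ-bonds C1–C4 and C5–C10; this tricycle is cut at C1–C10 and C4–C5 into a 6,8,12-trioxygenated (S)-carvone and 1-methylcyclobutene.
3. Forward order: the carvone ring (C5–C10) is oxygenated at C12, C6 and C8; both cyclobutanes arise in one [2+2] photocycloaddition; the ten-membered ring appears by thermal cycloreversion; then the γ-lactone is closed and the oxirane comes last.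
4. Stereochemistry: C7 comes from (S)-carvone; O6 and O8 enter anti to the C7 side chain; the E/Z alkene pair follows from the cis-fused photoadduct; C9 is set by chelation-controlled reduction beside the O8 MOM ether; C4/C5 by C6–OH-directed epoxidation.
5. Enabling feature: the 1,5-diene C10=C1–C2–C3–C4=C5 inside the ten-membered ring, with C1=C10 E and C4=C5 Z, is the imprint of a bicyclo[2.2.0]hexane (C1, C2, C3, C4, C5, C10) whose bonds C1–C4 and C5–C10 have been cleaved; the other ring atoms C5–C10 are the carvone six-membered ring.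

Key step: step 10

Remark: atoms carry germacrane numbers throughout (C1–C4 and C15 from the cyclobutene; C5–C10 with methyl C14 from the carvone ring, C9 being the carbonyl carbon; C11–C13 the isopropenyl carbons), while the systematic names of monocyclic compounds keep their own ring locants.

**Route**

Step 1
Reactants: 1 (S)-(+)-carvone
Product: 2 (5S)-5-(3-chloroprop-1-en-2-yl)-2-methylcyclohex-2-en-1-one
Conditions: Ca(OCl)2, CO2 (dry ice), CH2Cl2/H2O, 0 °C
Reagents that add atoms: calcium hypochlorite, [Ca+2].[O-]Cl.[O-]Cl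
Why: Ene-type allylic chlorination by HOCl formed in situ attacks only the electron-rich 1,1-disubstituted isopropenyl alkene and not the enone, so C12 is functionalised early, before any other nucleophilic alkene exists, and no stereocentre is touched.

Step 2
Reactants: 2 (5S)-5-(3-chloroprop-1-en-2-yl)-2-methylcyclohex-2-en-1-one
Product: 4 (5S)-5-(3-hydroxyprop-1-en-2-yl)-2-methylcyclohex-2-en-1-one, via allylic acetate 3 (not isolated)
Conditions: KOAc, NaI (cat.), DMF, 60 °C; then K2CO3 (cat.), MeOH, 0 °C
Reagents that add atoms: potassium acetate, CC(=O)[O-].[K+]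
Why: SN2 displacement of the primary allylic chloride by acetate followed by carbonate-catalysed transesterification with methanol is a standard two-stage hydrolysis that keeps hydroxide away from the enone.

Step 3
Reactants: 4 (5S)-5-(3-hydroxyprop-1-en-2-yl)-2-methylcyclohex-2-en-1-one
Product: 5 (5S)-5-[3-(methoxymethoxy)prop-1-en-2-yl]-2-methylcyclohex-2-en-1-one
Conditions: MOMCl, iPr2NEt, CH2Cl2, 0 °C → rt
Reagents that add atoms: chloromethyl methyl ether, COCCl
Why: Acetal protection of a primary alcohol by O-alkylation under amine base gives an ether that should survive strong base, peracid, light and heat.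

Step 4
Reactants: 5 (5S)-5-[3-(methoxymethoxy)prop-1-en-2-yl]-2-methylcyclohex-2-en-1-one
Product: 6 {[(5R)-5-[3-(methoxymethoxy)prop-1-en-2-yl]-2-methylcyclohexa-1,3-dien-1-yl]oxy}trimethylsilane (linear dienol ether, C9=C10 and C5=C6)
Conditions: MeMgBr, FeCl3 (cat.), Et2O, −20 → 0 °C; then TMSCl, Et3N, HMPA; pentane/cold aq. NaHCO3 work-up
Reagents that add atoms: chlorotrimethylsilane, C[Si](C)(C)Cl
Why: The iron-catalysed Grignard base (Kharasch reagent) removes the γ-hydrogen at C6 of enones to give the extended dienolate even when α′-hydrogens are present, and O-silylation then gives the 1-silyloxy-1,3-diene needed for γ-oxidation, with C7 unaffected.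

Step 5
Reactants: 6 linear trimethylsilyl dienol ether
Product: 7 (4R,5S)-4-hydroxy-5-[3-(methoxymethoxy)prop-1-en-2-yl]-2-methylcyclohex-2-en-1-one (O6 trans to the C7 side chain)
Conditions: mCPBA (1 equiv), NaHCO3, CH2Cl2, −20 °C; then aq. citric acid, THF
Reagents that add atoms: 3-chloroperbenzoic acid, OOC(=O)c1cccc(Cl)c1
Why: In this vinylogous Rubottom oxidation the peracid epoxidises the terminal C5=C6 bond of the dienol ether (the α-carbon C10 is fully substituted) from the face anti to the adjacent C7 side chain, and collapse of the epoxide with loss of silicon restores the enone with the new C6 hydroxyl trans to C7.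

Step 6
Reactants: 7 (4R,5S)-4-hydroxy enone
Product: 8 (4R,5S)-4-[(tert-butyldimethylsilyl)oxy]-5-[3-(methoxymethoxy)prop-1-en-2-yl]-2-methylcyclohex-2-en-1-one
Conditions: TBSCl, imidazole, DMF, rt
Reagents that add atoms: tert-butyldimethylsilyl chloride, CC(C)(C)[Si](C)(C)Cl
Why: Silylation of a secondary allylic alcohol is routine, and the bulky ether is chosen to shield the lower face of C5 in the photocycloaddition and to outlast the MOM groups.

Step 7
Reactants: 8 (4R,5S)-4-silyloxy enone
Product: 11 (4R,5R,6R)-4-[(tert-butyldimethylsilyl)oxy]-6-hydroxy-5-[3-(methoxymethoxy)prop-1-en-2-yl]-2-methylcyclohex-2-en-1-one, via silyl dienol ether 9 (not isolated), via silyloxy ketone 10 (not isolated)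
Conditions: LiN(iPr)2, THF, −78 °C; TMSCl; then mCPBA, NaHCO3, CH2Cl2, −20 °C; then citric acid, MeOH, 0 °C
Reagents that add atoms: 3-chloroperbenzoic acid, OOC(=O)c1cccc(Cl)c1
Why: In this Rubottom oxidation kinetic deprotonation occurs at the only α′-methylene (C8), and the peracid attacks the silyl enol ether anti to the neighbouring C7 substituent, so that after 1,4-silyl shift and methanolysis the C8 hydroxyl is trans to C7 and cis to O6.

Step 8
Reactants: 11 (4R,5R,6R)-6-hydroxy enone
Product: 12 (4R,5R,6R)-4-[(tert-butyldimethylsilyl)oxy]-6-(methoxymethoxy)-5-[3-(methoxymethoxy)prop-1-en-2-yl]-2-methylcyclohex-2-en-1-one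
Conditions: MOMCl, iPr2NEt, Bu4NI (cat.), CH2Cl2, 0 → 40 °C
Reagents that add atoms: chloromethyl methyl ether, COCCl
Why: Acetal protection of the α-ketol under non-enolising amine conditions installs a small chelating ether at O8 that will later direct the reduction of C9.

Step 9
Reactants: 12 protected enone; 13 1-methylcyclobutene
Product: 14 cis-anti-cis photoadduct (6-silyloxy-8,12-bis(methoxymethoxy) tricyclic C9 ketone; cyclobutane C1–C4–C5–C10 cis-fused on the ring face opposite O6 and O8; second cyclobutane C1–C2–C3–C4 anti to the six-membered ring; methyls on C4 and C10)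
Conditions: hν (350 nm, Pyrex), 13 (excess), CH2Cl2, −60 °C
Reagents that add atoms: none
Why: In this enone–alkene [2+2] photocycloaddition through the enone triplet, the β-carbon C5 joins the more substituted alkene carbon C4 (head-to-tail orientation typical of electron-rich alkenes, which also keeps the quaternary centres C4 and C10 apart) on the face anti to the C6 silyl ether and the C8 MOM ether, and closure of the 1,4-diradical gives the cis-fused cyclobutane with the cyclobutene ring anti to the six-membered ring, which fixes C1, C4, C5 and C10 relative to C6–C8.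

Step 10
Reactants: 14 cis-anti-cis photoadduct
Product: 15 (1(10)E,4Z)-6-[(tert-butyldimethylsilyl)oxy]-8,12-bis(methoxymethoxy)germacra-1(10),4,11(13)-trien-9-one
Conditions: PhMe (0.01 M, degassed), BHT (cat.), base-washed sealed tube, 190 °C
Reagents that add atoms: none
Why: Heating cleaves the strained central C1–C4 σ-bond of the bicyclo[2.2.0]hexane to a chair-like cyclohexane-1,4-diyl (radical centres C1 and C4), which fragments across C5–C10 so that C1=C10 and C4=C5 appear, overall a formal [σ2s+σ2a] cycloreversion. The closest known reaction type is the thermolysis of cyclohexenone–cyclobutene photoadducts (tricyclo[4.4.0.0(2,5)]decanones) to cis,trans-cyclodeca-1,5-dienes. The ten-membered ring is not closed by bond formation but arises by ring expansion, when the bond C5–C10 shared by the cyclobutane and the cyclohexanone is lost and the four- and six-membered rings merge. No new sp3 stereocentre is formed (C1, C4, C5 and C10 become trigonal, C6, C7 and C8 are untouched), and the two alkene geometries are governed by the cis fusion at C5–C10, which places C9 and C6 one equatorial and one axial on the chair diyl and so enforces one E and one Z alkene. Two selectivities are needed: cleavage of C5–C10 rather than C2–C3 (which would give a divinylcyclohexanone), favoured because only this mode conjugates the new C1=C10 bond with the C9 carbonyl, and E at C1=C10 with Z at C4=C5 rather than the reverse, secured because the cyclobutane lies anti to O6 and O8, so that in the cyclohexanone chair with equatorial C6, C7 and C8 substituents C9 is equatorial and C6 axial on the diyl ring. The enone conjugation of the product should also hold back a following Cope rearrangement, and the dilute, base-washed, radical-inhibited conditions serve the same purpose.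

Step 11
Reactants: 15 (1(10)E,4Z)-trienone
Product: 16 (1(10)E,4Z,9S)-6-[(tert-butyldimethylsilyl)oxy]-8,12-bis(methoxymethoxy)germacra-1(10),4,11(13)-trien-9-ol
Conditions: Zn(BH4)2, Et2O, −30 → 0 °C
Reagents that add atoms: none
Why: In this chelation-controlled 1,2-reduction the zinc ion bridges the C9 carbonyl and the O8 MOM ether and hydride adds from the peripheral face anti to C7 on C8 (Cram chelate model), which gives the 9S alcohol (8,9-anti) without conjugate reduction.

Step 12
Reactants: 16 (9S)-allylic alcohol; 17 isobutyric anhydride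
Product: 18 (1(10)E,4Z,9S)-6-[(tert-butyldimethylsilyl)oxy]-8,12-bis(methoxymethoxy)germacra-1(10),4,11(13)-trien-9-yl 2-methylpropanoate
Conditions: Et3N, DMAP (cat.), CH2Cl2, rt
Reagents that add atoms: none
Why: DMAP-catalysed acylation of the secondary allylic alcohol by the anhydride installs the isobutyrate with retention at C9.

Step 13
Reactants: 18 9-isobutyrate
Product: 19 (1(10)E,4Z,9S)-6-[(tert-butyldimethylsilyl)oxy]-8,12-dihydroxygermacra-1(10),4,11(13)-trien-9-yl 2-methylpropanoate
Conditions: ZnBr2, nPrSH, CH2Cl2, 0 °C, 10 min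
Reagents that add atoms: none
Why: Lewis acid/thiol cleavage of MOM ethers (ZnBr2 activates the acetal and the thiol captures the methoxymethyl unit) is fast at 0 °C and should spare the silyl ether, the allylic ester and the diene, and the crude diol is oxidised at once so that the ester cannot migrate from O9 to O8.

Step 14
Reactants: 19 8,12-diol
Product: 22 (1(10)E,4Z)-6-[(tert-butyldimethylsilyl)oxy]-9-(2-methylpropanoyloxy)germacra-1(10),4,11(13)-trien-12,8-olide, via hydroxy enal 20 (not isolated), via lactol 21 (not isolated)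
Conditions: MnO2 (activated, excess), CH2Cl2, rt
Reagents that add atoms: none
Why: In this oxidative lactonisation MnO2 oxidises only the primary allylic alcohol, the enal is trapped by the C8 hydroxyl as a five-membered lactol (O6 is still silylated, so no 6,12-lactol can form) and this allylic lactol is oxidised on to the α-methylene-γ-butyrolactone, with no stereocentre changed.

Step 15
Reactants: 22 silylated lactone
Product: 23 (1(10)E,4Z)-6-hydroxy-9-(2-methylpropanoyloxy)germacra-1(10),4,11(13)-trien-12,8-olide
Conditions: HF·pyridine, pyridine, THF, 0 °C → rt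
Reagents that add atoms: none
Why: Buffered fluoride cleavage of the secondary silyl ether needs no base, so the α-methylene lactone, the allylic ester and the diene should remain intact.

Step 16
Reactants: 23 6-hydroxy lactone
Product: 24 (1(10)E,4S,5R,6S,7S,8R,9S)-4,5-epoxy-6-hydroxy-9-(2-methylpropanoyloxy)germacra-1(10),11(13)-dien-12,8-olide (CNP0220196.2)
Conditions: VO(acac)2 (cat.), tBuOOH, PhH, rt
Reagents that add atoms: tert-butyl hydroperoxide, CC(C)(C)OO
Why: In this hydroxyl-directed epoxidation the vanadium alkoxide of the C6 alcohol delivers oxygen only to the allylic C4=C5 bond, syn to the hydroxyl in the conformer that keeps H6 in the alkene plane towards C3 (least A(1,3) strain), which gives the threo 4S,5R epoxy alcohol and leaves the C1=C10 and C11=C13 alkenes alone.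

**Compound list**

1 | (S)-(+)-carvone | CC1=CC[C@@H](CC1=O)C(C)=C | starting material
2 | (5S)-5-(3-chloroprop-1-en-2-yl)-2-methylcyclohex-2-en-1-one | O=C1C(C)=CC[C@H](C(=C)CCl)C1 | intermediate
3 | 2-[(1S)-4-methyl-5-oxocyclohex-3-en-1-yl]prop-2-en-1-yl acetate | O=C1C(C)=CC[C@H](C(=C)COC(C)=O)C1 | intermediate (not isolated)
4 | (5S)-5-(3-hydroxyprop-1-en-2-yl)-2-methylcyclohex-2-en-1-one | O=C1C(C)=CC[C@H](C(=C)CO)C1 | intermediate
5 | (5S)-5-[3-(methoxymethoxy)prop-1-en-2-yl]-2-methylcyclohex-2-en-1-one | O=C1C(C)=CC[C@H](C(=C)COCOC)C1 | intermediate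
6 | {[(5R)-5-[3-(methoxymethoxy)prop-1-en-2-yl]-2-methylcyclohexa-1,3-dien-1-yl]oxy}trimethylsilane | C[Si](C)(C)OC1=C(C)C=C[C@H](C(=C)COCOC)C1 | intermediate
7 | (4R,5S)-4-hydroxy-5-[3-(methoxymethoxy)prop-1-en-2-yl]-2-methylcyclohex-2-en-1-one | O=C1C(C)=C[C@@H](O)[C@H](C(=C)COCOC)C1 | intermediate
8 | (4R,5S)-4-[(tert-butyldimethylsilyl)oxy]-5-[3-(methoxymethoxy)prop-1-en-2-yl]-2-methylcyclohex-2-en-1-one | O=C1C(C)=C[C@@H](O[Si](C)(C)C(C)(C)C)[C@H](C(=C)COCOC)C1 | intermediate
9 | cross-conjugated trimethylsilyl dienol ether of 8 (C8=C9 and C10=C5) | C[Si](C)(C)OC1=C[C@@H](C(=C)COCOC)[C@H](O[Si](C)(C)C(C)(C)C)C=C1C | intermediate (not isolated)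
10 | 8-(trimethylsilyloxy) ketone (O8 trans to the C7 side chain) | O=C1C(C)=C[C@@H](O[Si](C)(C)C(C)(C)C)[C@H](C(=C)COCOC)[C@H]1O[Si](C)(C)C | intermediate (not isolated)
11 | (4R,5R,6R)-4-[(tert-butyldimethylsilyl)oxy]-6-hydroxy-5-[3-(methoxymethoxy)prop-1-en-2-yl]-2-methylcyclohex-2-en-1-one | O=C1C(C)=C[C@@H](O[Si](C)(C)C(C)(C)C)[C@H](C(=C)COCOC)[C@H]1O | intermediate
12 | (4R,5R,6R)-4-[(tert-butyldimethylsilyl)oxy]-6-(methoxymethoxy)-5-[3-(methoxymethoxy)prop-1-en-2-yl]-2-methylcyclohex-2-en-1-one | O=C1C(C)=C[C@@H](O[Si](C)(C)C(C)(C)C)[C@H](C(=C)COCOC)[C@H]1OCOC | intermediate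
13 | 1-methylcyclobutene | CC1=CCC1 | starting material
14 | cis-anti-cis photoadduct (tricyclic C9 ketone; cyclobutane C1–C4–C5–C10 on the face opposite O6 and O8) | O=C1[C@]2(C)[C@H]3CC[C@@]3(C)[C@@H]2[C@@H](O[Si](C)(C)C(C)(C)C)[C@H](C(=C)COCOC)[C@H]1OCOC | intermediate
15 | (1(10)E,4Z)-6-[(tert-butyldimethylsilyl)oxy]-8,12-bis(methoxymethoxy)germacra-1(10),4,11(13)-trien-9-one | O=C1/C(C)=C/CC/C(C)=C\[C@@H](O[Si](C)(C)C(C)(C)C)[C@H](C(=C)COCOC)[C@H]1OCOC | intermediate
16 | (1(10)E,4Z,9S)-6-[(tert-butyldimethylsilyl)oxy]-8,12-bis(methoxymethoxy)germacra-1(10),4,11(13)-trien-9-ol | O[C@H]1/C(C)=C/CC/C(C)=C\[C@@H](O[Si](C)(C)C(C)(C)C)[C@H](C(=C)COCOC)[C@H]1OCOC | intermediate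
17 | isobutyric anhydride | CC(C)C(=O)OC(=O)C(C)C | starting material
18 | 9-isobutyrate of 16 | CC(C)C(=O)O[C@H]1/C(C)=C/CC/C(C)=C\[C@@H](O[Si](C)(C)C(C)(C)C)[C@H](C(=C)COCOC)[C@H]1OCOC | intermediate
19 | 8,12-diol (6-silyl ether, 9-isobutyrate) | CC(C)C(=O)O[C@H]1/C(C)=C/CC/C(C)=C\[C@@H](O[Si](C)(C)C(C)(C)C)[C@H](C(=C)CO)[C@H]1O | intermediate
20 | 8-hydroxy C12 enal | CC(C)C(=O)O[C@H]1/C(C)=C/CC/C(C)=C\[C@@H](O[Si](C)(C)C(C)(C)C)[C@H](C(=C)C=O)[C@H]1O | intermediate (not isolated)
21 | 8,12-lactol (both C12 epimers) | C=C1C(O)O[C@@H]2[C@@H]1[C@H](O[Si](C)(C)C(C)(C)C)/C=C(C)\CC/C=C(\C)[C@@H]2OC(=O)C(C)C | intermediate (not isolated)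
22 | (1(10)E,4Z)-6-[(tert-butyldimethylsilyl)oxy]-9-(2-methylpropanoyloxy)germacra-1(10),4,11(13)-trien-12,8-olide | C=C1C(=O)O[C@@H]2[C@@H]1[C@H](O[Si](C)(C)C(C)(C)C)/C=C(C)\CC/C=C(\C)[C@@H]2OC(=O)C(C)C | intermediate
23 | (1(10)E,4Z)-6-hydroxy-9-(2-methylpropanoyloxy)germacra-1(10),4,11(13)-trien-12,8-olide | C=C1C(=O)O[C@@H]2[C@@H]1[C@H](O)/C=C(C)\CC/C=C(\C)[C@@H]2OC(=O)C(C)C | intermediate
24 | (1(10)E,4S,5R,6S,7S,8R,9S)-4,5-epoxy-6-hydroxy-9-(2-methylpropanoyloxy)germacra-1(10),11(13)-dien-12,8-olide | C=C1C(=O)O[C@@H]2[C@@H]1[C@H](O)[C@H]1O[C@@]1(C)CC/C=C(\C)[C@@H]2OC(=O)C(C)C | target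

**Step count and risks**

Total: 16 steps. Longest linear sequence: 16 steps (1 → 24).

Step 10 (key step). The danger is a further [3,3] shift of the new 1,5-diene to the cis-divinylcyclohexanone at the temperature needed, partition of the diyl towards C2–C3 cleavage, or isomerisation of the strained E-enone. The fallback runs the cycloreversion at the carbinol oxidation level, where no enone is present during heating. Setting out from 14, NaBH4 in MeOH would give the tricyclic C9 carbinol F1 (either C9 epimer serves). Heating it as in step 10 should give the (1(10)E,4Z)-cyclodecadien-9-ol F2, and allylic oxidation with MnO2 comes back to the route at 15.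

Step 9. Here the dangers are hydrogen abstraction by the excited ketone from the α′-alkoxymethyl ether, slow intermolecular addition to the congested trisubstituted enone with competing intramolecular addition of the C11=C13 alkene, and insufficient facial selectivity. The fallback moves the photocycloaddition ahead of the C8 oxygenation. Setting out from 8, irradiation with 13 would give the tricyclic ketone without O8 F3. Because C10 is quaternary, only C8 can be enolised, so KN(SiMe3)2 followed by 2-(phenylsulfonyl)-3-phenyloxaziridine should give the 8-hydroxy tricyclic ketone F4 with O8 trans to the C7 side chain. MOMCl/iPr2NEt then comes back to the route at 14.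

Step 4. The risk is loss of regiocontrol in the enolisation: competing α′-deprotonation at C8 would give the cross-conjugated dienol ether and, after oxidation, the wrong hydroxy ketone. The fallback reverses the order of the two oxygenations and blocks C8 before C6 is enolised kinetically.

- Setting out from 5, KN(SiMe3)2 and 2-(phenylsulfonyl)-3-phenyloxaziridine would give the trans 8-hydroxy enone F5, and TESCl/imidazole its triethylsilyl ether F6.
- The C8 methine then carries a silyloxy group, so LiN(iPr)2/TMSCl should deprotonate at C6 and give the linear trimethylsilyl dienol ether F7. mCPBA oxidises it to the 6-hydroxy-8-(triethylsilyloxy) enone F8.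
- TBSOTf/2,6-lutidine gives the 6-O-TBS-8-O-TES enone F9, and PPTS in MeOH removes only the triethylsilyl group, coming back to the route at 11.

Further compounds

F1 | step 10 | tricyclic C9 carbinol (14 reduced at C9, both epimers) | OC1[C@]2(C)[C@H]3CC[C@@]3(C)[C@@H]2[C@@H](O[Si](C)(C)C(C)(C)C)[C@H](C(=C)COCOC)[C@H]1OCOC
F2 | step 10 | (1(10)E,4Z)-6-[(tert-butyldimethylsilyl)oxy]-8,12-bis(methoxymethoxy)germacra-1(10),4,11(13)-trien-9-ol (both C9 epimers) | OC1/C(C)=C/CC/C(C)=C\[C@@H](O[Si](C)(C)C(C)(C)C)[C@H](C(=C)COCOC)[C@H]1OCOC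
F3 | step 9 | cis-anti-cis photoadduct of 8 and 13 (tricyclic ketone without O8) | O=C1[C@]2(C)[C@H]3CC[C@@]3(C)[C@@H]2[C@@H](O[Si](C)(C)C(C)(C)C)[C@H](C(=C)COCOC)C1
F4 | step 9 | 8-hydroxy tricyclic ketone (O8 trans to the C7 side chain) | O=C1[C@]2(C)[C@H]3CC[C@@]3(C)[C@@H]2[C@@H](O[Si](C)(C)C(C)(C)C)[C@H](C(=C)COCOC)[C@H]1O
F5 | step 4 | (5R,6R)-6-hydroxy-5-[3-(methoxymethoxy)prop-1-en-2-yl]-2-methylcyclohex-2-en-1-one | O=C1C(C)=CC[C@H](C(=C)COCOC)[C@H]1O
F6 | step 4 | triethylsilyl ether of F5 | O=C1C(C)=CC[C@H](C(=C)COCOC)[C@H]1O[Si](CC)(CC)CC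
F7 | step 4 | linear trimethylsilyl dienol ether of F6 (C9=C10 and C5=C6) | C[Si](C)(C)OC1=C(C)C=C[C@H](C(=C)COCOC)[C@H]1O[Si](CC)(CC)CC
F8 | step 4 | 6-hydroxy-8-(triethylsilyloxy) enone (O6 and O8 trans to the C7 side chain) | O=C1C(C)=C[C@@H](O)[C@H](C(=C)COCOC)[C@H]1O[Si](CC)(CC)CC
F9 | step 4 | 6-O-TBS-8-O-TES enone | O=C1C(C)=C[C@@H](O[Si](C)(C)C(C)(C)C)[C@H](C(=C)COCOC)[C@H]1O[Si](CC)(CC)CC
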